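**Retrosynthetic overview**

1. The side chain comes off first: the carbinol C–H (chelation-controlled ketone reduction), the C(=O)–ring C bond (aryl Grignard addition to a Weinreb amide) and the ring B O–CH bond (Mitsunobu inversion of ethyl (S)-lactate) lead back to phenol 21.
2. Oxolane C2–H and the C2–ring A bond lead back to γ-lactone 14 (aryllithium addition, then silane reduction of the 2-aryl oxocarbenium ion from the face opposite the two methyl groups).
3. The strategy rests on oxolane C4–C5. C5 carries O1 and ring B trans to the C4 methyl, and the C4 methyl is cis to the C3 methyl. If the C4 methyl is read as a reduced acyl carbon and C3 as the stereocentre of an (R)-methylsuccinate, C4–C5 is a syn-aldol bond and O1–C2 is the acyl bond of a lactone.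
4. Ring order: the γ-lactone (the later oxolane) is the only ring made, in step 4; rings A, B and C are bought arenes. Imide 6 is reached in three steps from a half-ester whose two carboxyl groups are already differentiated.

Key step: step 4

Remark: half-ester 1 is assumed to be purchasable as the single (R)-enantiomer; starting from it fixes which carboxyl carries the auxiliary, so no regioselective opening of methylsuccinic anhydride is needed.

**Route**

Step 1
Reactants: 1 (2R)-4-tert-butoxy-2-methyl-4-oxobutanoic acid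
Product: 2 4-tert-butyl 1-methyl (2R)-2-methylbutanedioate
Conditions: MeI, K2CO3, DMF, 23 °C
Reagents that add atoms: iodomethane, CI
Why: SN2 O-alkylation of the carboxylate by iodomethane should give the methyl ester without touching the α-stereocentre, which is not enolised by carbonate.

Step 2
Reactants: 2 4-tert-butyl 1-methyl (2R)-2-methylbutanedioate
Product: 3 (3R)-4-methoxy-3-methyl-4-oxobutanoic acid
Conditions: CF3CO2H, CH2Cl2, 0 → 23 °C
Reagents that add atoms: none
Why: Acidolysis of the tert-butyl ester (alkyl–oxygen cleavage, loss of 2-methylpropene) should free only the unbranched carboxyl group, since the methyl ester is inert to these conditions.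

Step 3
Reactants: 3 (3R)-4-methoxy-3-methyl-4-oxobutanoic acid; 4 (4S)-4-benzyl-1,3-oxazolidin-2-one
Product: 6 methyl (2R)-4-[(4S)-4-benzyl-2-oxo-1,3-oxazolidin-3-yl]-2-methyl-4-oxobutanoate, via mixed pivalic anhydride 5 (not isolated)
Conditions: t-BuCOCl, Et3N, THF, −20 °C; then 4, LiCl, −20 → 23 °C
Reagents that add atoms: none
Why: N-Acylation of the oxazolidinone through the mixed pivalic anhydride should occur at the unhindered succinyl carbonyl, and the LiCl/Et3N activation avoids a strong base, so the ester α-stereocentre is kept.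

Step 4
Reactants: 6 methyl (2R)-4-[(4S)-4-benzyl-2-oxo-1,3-oxazolidin-3-yl]-2-methyl-4-oxobutanoate; 7 4-(benzyloxy)-3-methoxybenzaldehyde
Product: 10 (4S)-4-benzyl-3-{[(2S,3S,4R)-2-[4-(benzyloxy)-3-methoxyphenyl]-4-methyl-5-oxooxolan-3-yl]carbonyl}-1,3-oxazolidin-2-one, via Z-boron enolate 8 (not isolated), via boron aldolate 9 (not isolated)
Conditions: Bu2BOTf, i-Pr2NEt, CH2Cl2, 0 °C; then 7, −78 → 23 °C; pH 7 phosphate buffer
Reagents that add atoms: none
Why: Soft enolisation with Bu2BOTf and i-Pr2NEt should convert only the imide into its Z-boron enolate 8, which adds to the aldehyde through a closed Zimmerman–Traxler chair (Evans syn-aldol) and forms the future oxolane C4–C5 bond in aldolate 9. The aldolate oxygen then attacks the neighbouring methyl ester in a 5-exo-trig acyl substitution, expelling methoxide onto boron and closing the γ-lactone, whose acyl C–O bond is the future O1–C2 bond. The closest known reaction type is the boron-mediated syn-aldol/lactonisation of succinate half-ester N-acyloxazolidinones with aldehydes, which gives trans paraconic-type lactones. Both new stereocentres are set by the (4S)-benzyl auxiliary: in the chair the oxazolidinone carbonyl points away from the enolate oxygen and the aldehyde, with its aryl group equatorial, approaches the enolate face remote from the benzyl group, so the syn aldolate results and closes to the lactone with ring B trans to the acyl group. The methyl-bearing centre from the (R)-half-ester is a spectator and ends cis to the acyl group, as needed for the cis C3/C4 methyl pair. The step needs enolate π-facial selectivity in the presence of this resident centre and imide-over-ester enolisation; the first is secured by the auxiliary, the second by the boron-chelating, more acidic imide.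

Step 5
Reactants: 10 (4S)-4-benzyl-3-{[(2S,3S,4R)-2-[4-(benzyloxy)-3-methoxyphenyl]-4-methyl-5-oxooxolan-3-yl]carbonyl}-1,3-oxazolidin-2-one
Product: 11 (2S,3S,4R)-2-[4-(benzyloxy)-3-methoxyphenyl]-4-methyl-5-oxooxolane-3-carboxylic acid
Conditions: LiOH, H2O2, THF/H2O, 0 °C; Na2SO3; 1 M HCl
Reagents that add atoms: hydrogen peroxide, OO
Why: Hydroperoxide attacks the exocyclic imide carbonyl selectively (Evans LiOOH cleavage), the peracid is reduced by sulfite, and any lactone opened by hydroxide should re-close on acidification because only the γ-lactone is possible; 0 °C keeps the α-centres from enolising.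

Step 6
Reactants: 11 (2S,3S,4R)-2-[4-(benzyloxy)-3-methoxyphenyl]-4-methyl-5-oxooxolane-3-carboxylic acid
Product: 12 (3R,4R,5S)-5-[4-(benzyloxy)-3-methoxyphenyl]-4-(hydroxymethyl)-3-methyloxolan-2-one
Conditions: BH3·SMe2, THF, 0 → 23 °C; MeOH
Reagents that add atoms: none
Why: Borane reduces a carboxylic acid through its acyloxyborane much faster than a lactone, so chemoselective reduction to the primary alcohol is expected with no stereocentre involved.

Step 7
Reactants: 12 (3R,4R,5S)-5-[4-(benzyloxy)-3-methoxyphenyl]-4-(hydroxymethyl)-3-methyloxolan-2-one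
Product: 13 (3R,4S,5S)-5-[4-(benzyloxy)-3-methoxyphenyl]-4-(iodomethyl)-3-methyloxolan-2-one
Conditions: I2, PPh3, imidazole, CH2Cl2, 0 → 23 °C
Reagents that add atoms: iodine, II
Why: Appel-type iodination (iodide displaces the alkoxyphosphonium at the primary carbon) should give the iodide under nearly neutral conditions that leave the lactone stereocentres alone.

Step 8
Reactants: 13 (3R,4S,5S)-5-[4-(benzyloxy)-3-methoxyphenyl]-4-(iodomethyl)-3-methyloxolan-2-one
Product: 14 (3R,4S,5S)-5-[4-(benzyloxy)-3-methoxyphenyl]-3,4-dimethyloxolan-2-one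
Conditions: Bu3SnH, AIBN (cat.), toluene, 80 °C
Reagents that add atoms: none
Why: Radical-chain dehalogenation turns the iodomethyl group into the C4 methyl; the primary radical is trapped by the tin hydride faster than it can fragment, and lactone and benzyl ether are inert.

Step 9
Reactants: 15 4-bromo-2-methoxyphenol
Product: 16 (4-bromo-2-methoxyphenoxy)(tert-butyl)dimethylsilane
Conditions: t-BuMe2SiCl, imidazole, DMF, 23 °C
Reagents that add atoms: tert-butyldimethylsilyl chloride, CC(C)(C)[Si](C)(C)Cl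
Why: Imidazole-mediated O-silylation of the phenol should give the silyl ether, which tolerates halogen–metal exchange and magnesium insertion and is orthogonal to the benzyl ether on ring B.

Step 10
Reactants: 16 (4-bromo-2-methoxyphenoxy)(tert-butyl)dimethylsilane; 14 (3R,4S,5S)-5-[4-(benzyloxy)-3-methoxyphenyl]-3,4-dimethyloxolan-2-one
Product: 18 (3R,4S,5S)-5-[4-(benzyloxy)-3-methoxyphenyl]-2-(4-{[tert-butyl(dimethyl)silyl]oxy}-3-methoxyphenyl)-3,4-dimethyloxolan-2-ol (C2 anomers), via aryllithium 17 (not isolated)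
Conditions: n-BuLi, THF, −78 °C; then 14, −78 °C; aq. NH4Cl
Reagents that add atoms: none
Why: Bromine–lithium exchange followed by 1,2-addition to the lactone carbonyl should stop at the lithium hemiketalate at −78 °C, and this temperature also disfavours enolisation of the lactone, so the cis C3 methyl is kept.

Step 11
Reactants: 18 (3R,4S,5S)-5-[4-(benzyloxy)-3-methoxyphenyl]-2-(4-{[tert-butyl(dimethyl)silyl]oxy}-3-methoxyphenyl)-3,4-dimethyloxolan-2-ol
Product: 20 tert-butyl{4-[(2S,3R,4S,5S)-5-[4-(benzyloxy)-3-methoxyphenyl]-3,4-dimethyloxolan-2-yl]-2-methoxyphenoxy}dimethylsilane, via oxocarbenium ion 19 (not isolated)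
Conditions: Et3SiH, BF3·OEt2, CH2Cl2, −78 °C
Reagents that add atoms: none
Why: Ionic hydrogenation: BF3 ionises the crude hemiketal to the 2-aryl oxocarbenium ion and the silane should deliver hydride to the face opposite the C3 and C4 methyl groups, so ring A ends cis to the C3 methyl (C2 = S), while −78 °C suppresses proton loss to the enol ether that would epimerise C3.

Step 12
Reactants: 20 tert-butyl{4-[(2S,3R,4S,5S)-5-[4-(benzyloxy)-3-methoxyphenyl]-3,4-dimethyloxolan-2-yl]-2-methoxyphenoxy}dimethylsilane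
Product: 21 4-[(2S,3S,4R,5S)-5-(4-{[tert-butyl(dimethyl)silyl]oxy}-3-methoxyphenyl)-3,4-dimethyloxolan-2-yl]-2-methoxyphenol
Conditions: H2 (1 atm), Pd/C, EtOAc, 23 °C
Reagents that add atoms: none
Why: Hydrogenolysis of the aryl benzyl ether is much faster than cleavage of the dialkyl benzylic C–O bonds of the oxolane in a neutral, non-protic solvent, so only the ring B phenol should be freed.

Step 13
Reactants: 21 4-[(2S,3S,4R,5S)-5-(4-{[tert-butyl(dimethyl)silyl]oxy}-3-methoxyphenyl)-3,4-dimethyloxolan-2-yl]-2-methoxyphenol; 22 ethyl (2S)-2-hydroxypropanoate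
Product: 23 ethyl (2R)-2-{4-[(2S,3S,4R,5S)-5-(4-{[tert-butyl(dimethyl)silyl]oxy}-3-methoxyphenyl)-3,4-dimethyloxolan-2-yl]-2-methoxyphenoxy}propanoate
Conditions: PPh3, DIAD, THF, 0 → 23 °C
Reagents that add atoms: none
Why: Mitsunobu etherification: the phenol displaces the activated lactate hydroxyl by SN2 with clean inversion, which sets the aryloxy-bearing carbon as R.

Step 14
Reactants: 23 ethyl (2R)-2-{4-[(2S,3S,4R,5S)-5-(4-{[tert-butyl(dimethyl)silyl]oxy}-3-methoxyphenyl)-3,4-dimethyloxolan-2-yl]-2-methoxyphenoxy}propanoate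
Product: 24 (2R)-2-{4-[(2S,3S,4R,5S)-5-(4-{[tert-butyl(dimethyl)silyl]oxy}-3-methoxyphenyl)-3,4-dimethyloxolan-2-yl]-2-methoxyphenoxy}-N-methoxy-N-methylpropanamide
Conditions: MeNH(OMe)·HCl, i-PrMgCl, THF, −20 → 0 °C
Reagents that add atoms: N,O-dimethylhydroxylamine hydrochloride, CNOC.Cl
Why: Aminolysis of the ester by the chloromagnesium amide made in the flask (Weinreb amide formation) should proceed below 0 °C with a weakly basic nucleophile, so the α-aryloxy stereocentre is not enolised.

Step 15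
Reactants: 16 (4-bromo-2-methoxyphenoxy)(tert-butyl)dimethylsilane; 24 (2R)-2-{4-[(2S,3S,4R,5S)-5-(4-{[tert-butyl(dimethyl)silyl]oxy}-3-methoxyphenyl)-3,4-dimethyloxolan-2-yl]-2-methoxyphenoxy}-N-methoxy-N-methylpropanamide
Product: 26 (2R)-1-(4-{[tert-butyl(dimethyl)silyl]oxy}-3-methoxyphenyl)-2-{4-[(2S,3S,4R,5S)-5-(4-{[tert-butyl(dimethyl)silyl]oxy}-3-methoxyphenyl)-3,4-dimethyloxolan-2-yl]-2-methoxyphenoxy}propan-1-one, via aryl Grignard reagent 25 (not isolated)
Conditions: Mg, I2 (cat.), THF, 23 → 50 °C; then 24, THF, −20 → 0 °C; cold aq. NH4Cl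
Reagents that add atoms: none
Why: Weinreb ketone synthesis: magnesium insertion into the aryl bromide gives the aryl Grignard reagent, whose magnesium-chelated tetrahedral adduct with the amide survives until the cold quench, so single addition is expected, and the Grignard reagent is a weaker base than an aryllithium, which protects the α-aryloxy stereocentre.

Step 16
Reactants: 26 (2R)-1-(4-{[tert-butyl(dimethyl)silyl]oxy}-3-methoxyphenyl)-2-{4-[(2S,3S,4R,5S)-5-(4-{[tert-butyl(dimethyl)silyl]oxy}-3-methoxyphenyl)-3,4-dimethyloxolan-2-yl]-2-methoxyphenoxy}propan-1-one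
Product: 27 (1S,2R)-1-(4-{[tert-butyl(dimethyl)silyl]oxy}-3-methoxyphenyl)-2-{4-[(2S,3S,4R,5S)-5-(4-{[tert-butyl(dimethyl)silyl]oxy}-3-methoxyphenyl)-3,4-dimethyloxolan-2-yl]-2-methoxyphenoxy}propan-1-ol
Conditions: Zn(BH4)2, Et2O, −30 → 0 °C; aq. NH4Cl
Reagents that add atoms: none
Why: Chelation-controlled reduction (Cram-chelate model): divalent zinc bridges the carbonyl and aryloxy oxygens in a five-membered chelate and hydride should enter from the face bearing the α-hydrogen rather than the methyl, giving the erythro (1S,2R) alcohol.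

Step 17
Reactants: 27 (1S,2R)-1-(4-{[tert-butyl(dimethyl)silyl]oxy}-3-methoxyphenyl)-2-{4-[(2S,3S,4R,5S)-5-(4-{[tert-butyl(dimethyl)silyl]oxy}-3-methoxyphenyl)-3,4-dimethyloxolan-2-yl]-2-methoxyphenoxy}propan-1-ol
Product: 28 (1S,2R)-1-(4-hydroxy-3-methoxyphenyl)-2-{4-[(2S,3S,4R,5S)-5-(4-hydroxy-3-methoxyphenyl)-3,4-dimethyloxolan-2-yl]-2-methoxyphenoxy}propan-1-ol
Conditions: Bu4NF, AcOH, THF, 0 °C
Reagents that add atoms: none
Why: Fluoride cleaves both aryl silyl ethers, and the acetic acid buffer keeps the freed phenols from ionising to phenoxides, which could otherwise open the oxolane or the benzylic alcohol through quinone methides.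

**Compound list**

1 | (2R)-4-tert-butoxy-2-methyl-4-oxobutanoic acid | C[C@H](CC(=O)OC(C)(C)C)C(=O)O | starting material
2 | 4-tert-butyl 1-methyl (2R)-2-methylbutanedioate | COC(=O)[C@H](C)CC(=O)OC(C)(C)C | intermediate
3 | (3R)-4-methoxy-3-methyl-4-oxobutanoic acid | COC(=O)[C@H](C)CC(=O)O | intermediate
4 | (4S)-4-benzyl-1,3-oxazolidin-2-one | O=C1OC[C@H](Cc2ccccc2)N1 | starting material
5 | (3R)-4-methoxy-3-methyl-4-oxobutanoic 2,2-dimethylpropanoic anhydride (formed in the flask) | COC(=O)[C@H](C)CC(=O)OC(=O)C(C)(C)C | intermediate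
6 | methyl (2R)-4-[(4S)-4-benzyl-2-oxo-1,3-oxazolidin-3-yl]-2-methyl-4-oxobutanoate | COC(=O)[C@H](C)CC(=O)N1[C@@H](Cc2ccccc2)COC1=O | intermediate
7 | 4-(benzyloxy)-3-methoxybenzaldehyde | COc1cc(C=O)ccc1OCc1ccccc1 | starting material
8 | Z-dibutylboron enolate of 6 (formed in the flask) | COC(=O)[C@H](C)/C=C(\OB(CCCC)CCCC)N1[C@@H](Cc2ccccc2)COC1=O | intermediate
9 | dibutylboron syn-aldolate of 6 and 7 (formed in the flask) | COC(=O)[C@H](C)[C@@H]([C@H](OB(CCCC)CCCC)c1ccc(OCc2ccccc2)c(OC)c1)C(=O)N1[C@@H](Cc2ccccc2)COC1=O | intermediate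
10 | (4S)-4-benzyl-3-{[(2S,3S,4R)-2-[4-(benzyloxy)-3-methoxyphenyl]-4-methyl-5-oxooxolan-3-yl]carbonyl}-1,3-oxazolidin-2-one | O=C1O[C@H](c2ccc(OCc3ccccc3)c(OC)c2)[C@@H](C(=O)N2[C@@H](Cc3ccccc3)COC2=O)[C@H]1C | intermediate
11 | (2S,3S,4R)-2-[4-(benzyloxy)-3-methoxyphenyl]-4-methyl-5-oxooxolane-3-carboxylic acid | O=C1O[C@H](c2ccc(OCc3ccccc3)c(OC)c2)[C@@H](C(=O)O)[C@H]1C | intermediate
12 | (3R,4R,5S)-5-[4-(benzyloxy)-3-methoxyphenyl]-4-(hydroxymethyl)-3-methyloxolan-2-one | O=C1O[C@H](c2ccc(OCc3ccccc3)c(OC)c2)[C@@H](CO)[C@H]1C | intermediate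
13 | (3R,4S,5S)-5-[4-(benzyloxy)-3-methoxyphenyl]-4-(iodomethyl)-3-methyloxolan-2-one | O=C1O[C@H](c2ccc(OCc3ccccc3)c(OC)c2)[C@@H](CI)[C@H]1C | intermediate
14 | (3R,4S,5S)-5-[4-(benzyloxy)-3-methoxyphenyl]-3,4-dimethyloxolan-2-one | O=C1O[C@H](c2ccc(OCc3ccccc3)c(OC)c2)[C@@H](C)[C@H]1C | intermediate
15 | 4-bromo-2-methoxyphenol | COc1cc(Br)ccc1O | starting material
16 | (4-bromo-2-methoxyphenoxy)(tert-butyl)dimethylsilane | COc1cc(Br)ccc1O[Si](C)(C)C(C)(C)C | intermediate
17 | (4-{[tert-butyl(dimethyl)silyl]oxy}-3-methoxyphenyl)lithium (formed in the flask) | [Li]c1ccc(O[Si](C)(C)C(C)(C)C)c(OC)c1 | intermediate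
18 | (3R,4S,5S)-5-[4-(benzyloxy)-3-methoxyphenyl]-2-(4-{[tert-butyl(dimethyl)silyl]oxy}-3-methoxyphenyl)-3,4-dimethyloxolan-2-ol (C2 anomers) | COc1cc(C2(O)O[C@H](c3ccc(OCc4ccccc4)c(OC)c3)[C@@H](C)[C@H]2C)ccc1O[Si](C)(C)C(C)(C)C | intermediate
19 | (3R,4S,5S)-5-[4-(benzyloxy)-3-methoxyphenyl]-2-(4-{[tert-butyl(dimethyl)silyl]oxy}-3-methoxyphenyl)-3,4-dimethyl-4,5-dihydro-3H-furan-1-ium (formed in the flask) | COc1cc(C2=[O+][C@H](c3ccc(OCc4ccccc4)c(OC)c3)[C@@H](C)[C@H]2C)ccc1O[Si](C)(C)C(C)(C)C | intermediate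
20 | tert-butyl{4-[(2S,3R,4S,5S)-5-[4-(benzyloxy)-3-methoxyphenyl]-3,4-dimethyloxolan-2-yl]-2-methoxyphenoxy}dimethylsilane | COc1cc([C@H]2O[C@H](c3ccc(OCc4ccccc4)c(OC)c3)[C@@H](C)[C@H]2C)ccc1O[Si](C)(C)C(C)(C)C | intermediate
21 | 4-[(2S,3S,4R,5S)-5-(4-{[tert-butyl(dimethyl)silyl]oxy}-3-methoxyphenyl)-3,4-dimethyloxolan-2-yl]-2-methoxyphenol | COc1cc([C@H]2O[C@H](c3ccc(O)c(OC)c3)[C@@H](C)[C@H]2C)ccc1O[Si](C)(C)C(C)(C)C | intermediate
22 | ethyl (2S)-2-hydroxypropanoate | CCOC(=O)[C@H](C)O | starting material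
23 | ethyl (2R)-2-{4-[(2S,3S,4R,5S)-5-(4-{[tert-butyl(dimethyl)silyl]oxy}-3-methoxyphenyl)-3,4-dimethyloxolan-2-yl]-2-methoxyphenoxy}propanoate | COc1cc([C@H]2O[C@H](c3ccc(O[C@H](C)C(=O)OCC)c(OC)c3)[C@@H](C)[C@H]2C)ccc1O[Si](C)(C)C(C)(C)C | intermediate
24 | (2R)-2-{4-[(2S,3S,4R,5S)-5-(4-{[tert-butyl(dimethyl)silyl]oxy}-3-methoxyphenyl)-3,4-dimethyloxolan-2-yl]-2-methoxyphenoxy}-N-methoxy-N-methylpropanamide | COc1cc([C@H]2O[C@H](c3ccc(O[C@H](C)C(=O)N(C)OC)c(OC)c3)[C@@H](C)[C@H]2C)ccc1O[Si](C)(C)C(C)(C)C | intermediate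
25 | bromo(4-{[tert-butyl(dimethyl)silyl]oxy}-3-methoxyphenyl)magnesium (formed in the flask) | Br[Mg]c1ccc(O[Si](C)(C)C(C)(C)C)c(OC)c1 | intermediate
26 | (2R)-1-(4-{[tert-butyl(dimethyl)silyl]oxy}-3-methoxyphenyl)-2-{4-[(2S,3S,4R,5S)-5-(4-{[tert-butyl(dimethyl)silyl]oxy}-3-methoxyphenyl)-3,4-dimethyloxolan-2-yl]-2-methoxyphenoxy}propan-1-one | COc1cc([C@H]2O[C@H](c3ccc(O[C@H](C)C(=O)c4ccc(O[Si](C)(C)C(C)(C)C)c(OC)c4)c(OC)c3)[C@@H](C)[C@H]2C)ccc1O[Si](C)(C)C(C)(C)C | intermediate
27 | (1S,2R)-1-(4-{[tert-butyl(dimethyl)silyl]oxy}-3-methoxyphenyl)-2-{4-[(2S,3S,4R,5S)-5-(4-{[tert-butyl(dimethyl)silyl]oxy}-3-methoxyphenyl)-3,4-dimethyloxolan-2-yl]-2-methoxyphenoxy}propan-1-ol | COc1cc([C@H]2O[C@H](c3ccc(O[C@H](C)[C@@H](O)c4ccc(O[Si](C)(C)C(C)(C)C)c(OC)c4)c(OC)c3)[C@@H](C)[C@H]2C)ccc1O[Si](C)(C)C(C)(C)C | intermediate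
28 | (1S,2R)-1-(4-hydroxy-3-methoxyphenyl)-2-{4-[(2S,3S,4R,5S)-5-(4-hydroxy-3-methoxyphenyl)-3,4-dimethyloxolan-2-yl]-2-methoxyphenoxy}propan-1-ol | COc1cc([C@H]2O[C@H](c3ccc(O[C@H](C)[C@@H](O)c4ccc(O)c(OC)c4)c(OC)c3)[C@@H](C)[C@H]2C)ccc1O | target

**Step count and risks**

Total step count: 17. Longest linear sequence: 16 steps (steps 1–8 and 10–17, from 1 to 28); step 9 is a one-step branch that supplies rings A and C.

The three steps most likely to fail:

Step 4. The enolate is β-branched and the aldehyde is electron-rich, so addition may be slow. The resident methyl-bearing centre may erode the facial selectivity set by the auxiliary. The boron aldolate may also fail to close fully onto the α-branched ester. The fallback sets out from acid 3 and keeps the same bond construction with a different enolate class. Acid 3 is coupled with purchased (4S)-4-benzyl-1,3-thiazolidine-2-thione (EDC·HCl, DMAP, CH2Cl2) to give methyl (2R)-4-[(4S)-4-benzyl-2-sulfanylidene-1,3-thiazolidin-3-yl]-2-methyl-4-oxobutanoate F1. Its chlorotitanium enolate (TiCl4, i-Pr2NEt, N-methylpyrrolidinone, CH2Cl2, −78 → 0 °C) is expected to add to 7 in the same syn sense. Lactonisation, completed if needed by brief treatment of the crude with catalytic camphorsulfonic acid, should give (4S)-4-benzyl-3-{[(2S,3S,4R)-2-[4-(benzyloxy)-3-methoxyphenyl]-4-methyl-5-oxooxolan-3-yl]carbonyl}-1,3-thiazolidine-2-thione F2. The activated thioimide is then cleaved reductively with NaBH4 (THF/H2O, 0 °C), which should spare the lactone, and the route is rejoined at alcohol 12, bypassing 11.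

Step 11. The oxocarbenium ion may lose the C3 proton to the enol ether and be reprotonated, which epimerises C3. Hydride may also be delivered to the wrong face, or the product may ionise at benzylic C5 if the mixture warms. The fallback sets out from hemiketal 18. It is dehydrated on purpose (pyridinium p-toluenesulfonate (cat.), toluene, 4 Å sieves, 60 °C) to tert-butyl{4-[(4S,5S)-5-[4-(benzyloxy)-3-methoxyphenyl]-3,4-dimethyl-4,5-dihydrofuran-2-yl]-2-methoxyphenoxy}dimethylsilane F3. Hydrogenation (H2, Pd/C, EtOAc) then adds both hydrogens to C2=C3 in a syn fashion, expectedly from the face opposite the allylic C4 methyl. Ring A and the C3 methyl therefore end cis to each other and to the C4 methyl, and C3 is set afresh, which also repairs any epimerisation incurred in step 10. The benzyl ether is cleaved in the same operation, so the route is rejoined at phenol 21.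

Step 16. The aryloxy oxygen is a weak donor, so chelation may be loose and face selectivity in the hydride transfer poor. Ketone 26 may also epimerise at its α-carbon before it is reduced. The fallback sets out from Weinreb amide 24 and sets the carbinol centre in a C–C bond formation instead. Amide 24 is reduced (i-Bu2AlH, THF, −78 °C) to (2R)-2-{4-[(2S,3S,4R,5S)-5-(4-{[tert-butyl(dimethyl)silyl]oxy}-3-methoxyphenyl)-3,4-dimethyloxolan-2-yl]-2-methoxyphenoxy}propanal F4, which is used crude. Aryl Grignard reagent 25, made from 16 and Mg as in step 15, is transmetalated with ClTi(OiPr)3 (THF, −78 °C) to (4-{[tert-butyl(dimethyl)silyl]oxy}-3-methoxyphenyl)tri(propan-2-yloxy)titanium F5. This non-chelating aryl donor should add to F4 under polar Felkin–Anh control, anti to the aryloxy group, to give the erythro (1S,2R) alcohol, and the route is rejoined at 27, bypassing 26.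

**Further compounds**

F1 | step 4 | methyl (2R)-4-[(4S)-4-benzyl-2-sulfanylidene-1,3-thiazolidin-3-yl]-2-methyl-4-oxobutanoate | COC(=O)[C@H](C)CC(=O)N1[C@@H](Cc2ccccc2)CSC1=S
F2 | step 4 | (4S)-4-benzyl-3-{[(2S,3S,4R)-2-[4-(benzyloxy)-3-methoxyphenyl]-4-methyl-5-oxooxolan-3-yl]carbonyl}-1,3-thiazolidine-2-thione | O=C1O[C@H](c2ccc(OCc3ccccc3)c(OC)c2)[C@@H](C(=O)N2[C@@H](Cc3ccccc3)CSC2=S)[C@H]1C
F3 | step 11 | tert-butyl{4-[(4S,5S)-5-[4-(benzyloxy)-3-methoxyphenyl]-3,4-dimethyl-4,5-dihydrofuran-2-yl]-2-methoxyphenoxy}dimethylsilane | COc1cc(C=2O[C@H](c3ccc(OCc4ccccc4)c(OC)c3)[C@@H](C)C=2C)ccc1O[Si](C)(C)C(C)(C)C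
F4 | step 16 | (2R)-2-{4-[(2S,3S,4R,5S)-5-(4-{[tert-butyl(dimethyl)silyl]oxy}-3-methoxyphenyl)-3,4-dimethyloxolan-2-yl]-2-methoxyphenoxy}propanal | COc1cc([C@H]2O[C@H](c3ccc(O[C@H](C)C=O)c(OC)c3)[C@@H](C)[C@H]2C)ccc1O[Si](C)(C)C(C)(C)C
F5 | step 16 | (4-{[tert-butyl(dimethyl)silyl]oxy}-3-methoxyphenyl)tri(propan-2-yloxy)titanium | CC(C)O[Ti](OC(C)C)(OC(C)C)c1ccc(O[Si](C)(C)C(C)(C)C)c(OC)c1
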